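**Retrosynthetic overview**

1. The strategy rests on the 1,2-dioxane ring (O1–O2–C3–C4–C5–C6): its two peroxide-bound carbons C3 and C6 stand 1,4 to each other across C4–C5, the spacing of a 1,4-diketone bridged by H2O2.
2. Diene arm: the C9–C10 bond by Suzuki coupling of vinyl iodide 21 with boronate 24; the C8 methyl and C9 iodide by carboalumination–iodination of the terminal alkyne of 19.
3. C6–CH3 and C3–H: methyl, then hydride, delivered pseudo-axially to the two peroxyketal carbons of 17 (C6 first), both relayed from the C4 methyl.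
4. O1–C6 and O2–C3: double peroxyketalisation of diketone 14 with H2O2 (step 6), which closes the only ring of the target; the lactone ring of 10 is transient.
5. Diketone 14: Evans allylation (sets C4), ozonolysis, zinc propargylation with lactonisation, Claisen opening of the lactone, oxidation.

Key step: step 6

Assumption: ring numbering O1, O2, C3 (acetate arm), C4 (methyl), C5, C6 is used for the open-chain precursors too; the alkyne is carried unprotected because no step here needs a silyl cap; 16 and 17 are anomeric mixtures at C3 and C6 that equilibrate under acid, are drawn as the diaxial dihydroxy and dimethoxy forms, and both centres are re-set in steps 8 and 9.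

**Route**

Step 1
Reactants: 1 (4S)-4-benzyl-3-propanoyl-1,3-oxazolidin-2-one; 2 allyl iodide
Product: 4 (4S)-4-benzyl-3-[(2R)-2-methylpent-4-enoyl]-1,3-oxazolidin-2-one, via sodium enolate 3 (not isolated)
Conditions: NaN(SiMe3)2, THF, −78 °C; then 2, −78 → −40 °C
Reagents that add atoms: none
Why: Evans asymmetric alkylation: the chelated sodium Z-enolate 3 is shielded on one face by the benzyl group of the auxiliary, so allyl iodide enters from the other face and sets the methyl-bearing centre (C4 of the target) as R.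

Step 2
Reactants: 4 (4S)-4-benzyl-3-[(2R)-2-methylpent-4-enoyl]-1,3-oxazolidin-2-one
Product: 6 (4S)-4-benzyl-3-[(2R)-2-methyl-4-oxobutanoyl]-1,3-oxazolidin-2-one, via ozonide 5 (not isolated)
Conditions: O3, CH2Cl2, −78 °C; then PPh3, −78 °C → rt
Reagents that add atoms: ozone, O=[O+][O-]
Why: Ozonolysis of the monosubstituted alkene with reductive cleavage of ozonide 5 by PPh3; the stereocentre is β to the new aldehyde and cannot enolise toward it.

Step 3
Reactants: 6 (4S)-4-benzyl-3-[(2R)-2-methyl-4-oxobutanoyl]-1,3-oxazolidin-2-one; 7 propargyl bromide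
Product: 10 (3R,5RS)-3-methyl-5-(prop-2-yn-1-yl)oxolan-2-one, via allenylzinc bromide 8 (not isolated), via hydroxy imide 9 (not isolated)
Conditions: Zn dust, THF, 0 °C → rt; aqueous work-up; then DBU (0.2 equiv), CH2Cl2, rt
Reagents that add atoms: none
Why: Barbier-type zinc propargylation, in which allenylzinc bromide 8 adds through an SE2′ transition state to the aldehyde only and gives homopropargylic alcohol 9, whose hydroxyl then displaces the oxazolidinone by 5-exo-trig acyl transfer under DBU catalysis; the carbinol centre forms unselectively and is erased in step 5.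

Step 4
Reactants: 10 (3R,5RS)-3-methyl-5-(prop-2-yn-1-yl)oxolan-2-one; 11 methyl acetate
Product: 13 methyl (4R,6RS)-6-hydroxy-4-methyl-3-oxonon-8-ynoate, via lithium enolate 12 (not isolated)
Conditions: LiN(iPr)2 (2.4 equiv), 11 (2.5 equiv), THF, −78 °C; then 10, −78 °C; AcOH, −78 °C
Reagents that add atoms: none
Why: Crossed Claisen-type acylation of lithium enolate 12 by the lactone: the tetrahedral lithium lactolate persists at −78 °C so only one addition occurs, and carbonyl addition should outrun enolisation of the lactone so C4 is kept; the product equilibrates with its five-membered cyclic hemiketal, which is inconsequential.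

Step 5
Reactants: 13 methyl (4R,6RS)-6-hydroxy-4-methyl-3-oxonon-8-ynoate
Product: 14 methyl (4R)-4-methyl-3,6-dioxonon-8-ynoate
Conditions: Dess–Martin periodinane, NaHCO3, CH2Cl2, 0 °C → rt; used without chromatography on silica
Reagents that add atoms: none
Why: Dess–Martin oxidation of the secondary alcohol (through the open-chain tautomer) under buffered, non-basic conditions, which spare the β-keto ester and avoid isomerisation of the β,γ-alkynyl ketone to the allenone and Paal–Knorr furan formation.

Step 6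
Reactants: 14 methyl (4R)-4-methyl-3,6-dioxonon-8-ynoate
Product: 16 methyl 2-[(3S,4R,6R)-3,6-dihydroxy-4-methyl-6-(prop-2-yn-1-yl)-1,2-dioxan-3-yl]acetate, via hydroxy hydroperoxide 15 (not isolated)
Conditions: anhydrous H2O2 in Et2O (1.05 equiv), MgSO4, PPTS (2 mol %), Et2O (0.02 M), 0 °C → rt
Reagents that add atoms: hydrogen peroxide, OO
Why: H2O2 adds first to the unhindered, inductively activated C6 carbonyl to give hydroxy hydroperoxide 15, whose OOH then adds to the C3 carbonyl, so the O1–C6 and O2–C3 bonds form in turn; the closest known reaction is the condensation of 1,4-diketones with H2O2 to 3,6-dihydroxy-1,2-dioxanes (cyclic bis-peroxyhemiketals). The 1,2-dioxane closes by 6-exo-trig attack of the hydroperoxide oxygen on the C3 carbonyl. C3 and C6 become hemiketal centres that equilibrate by ring–chain tautomerism, so they are under thermodynamic control (anomeric effect: both hydroxyls axial, both carbon arms equatorial, anchored by the equatorial C4 methyl) and no permanent stereocentre is created here. The step needs chemoselectivity for the monomeric cyclic adduct over geminal dihydroperoxides, tetraoxanes and the bridged ozonide formed by dehydration, which one equivalent of H2O2, high dilution and the entropic advantage of six-membered closure should secure. It also needs retention at C4, which the near-neutral anhydrous medium and the preference of the C3 ketone to enolise toward C2 (β-keto ester) protect.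

Step 7
Reactants: 16 methyl 2-[(3S,4R,6R)-3,6-dihydroxy-4-methyl-6-(prop-2-yn-1-yl)-1,2-dioxan-3-yl]acetate
Product: 17 methyl 2-[(3S,4R,6R)-3,6-dimethoxy-4-methyl-6-(prop-2-yn-1-yl)-1,2-dioxan-3-yl]acetate
Conditions: MeOH, HC(OMe)3 (3 equiv), PPTS (10 mol %), 0 °C → rt
Reagents that add atoms: methanol, CO
Why: Acid-catalysed exchange of both hemiketal hydroxyls for methoxy through ring-retained peroxycarbenium ions (peroxyketal formation, the analogue of Fischer glycosidation), driven by the orthoformate water scavenger, with the anomeric effect placing both methoxy groups axial; capping removes the acidic hydroxyls, whose aluminium alkoxides would fragment in step 8.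

Step 8
Reactants: 17 methyl 2-[(3S,4R,6R)-3,6-dimethoxy-4-methyl-6-(prop-2-yn-1-yl)-1,2-dioxan-3-yl]acetate
Product: 18 methyl 2-[(3S,4R,6R)-3-methoxy-4,6-dimethyl-6-(prop-2-yn-1-yl)-1,2-dioxan-3-yl]acetate
Conditions: Me3Al (4 equiv), CH2Cl2, −78 °C; then TMSOTf (0.2 equiv), −78 → −30 °C; aq. KNaC4H4O6 work-up
Reagents that add atoms: trimethylaluminium, C[Al](C)C
Why: Proposed new method: excess Me3Al first complexes the ester carbonyl, which deactivates the neighbouring C3 ketal, so the promoter ionises the C6 methoxy group to a peroxycarbenium ion, and the methylaluminate then transfers methyl along the pseudo-axial trajectory of the half-chair that keeps C4-Me pseudo-equatorial, placing the new methyl axial and trans to C4-Me, i.e. (6R); the closest known reactions are the Lewis-acid-mediated allylation of peroxyketals through peroxycarbenium ions (Sakurai type) and the axial C-methylation of cyclic ketals and anomeric fluorides with Me3Al.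

Step 9
Reactants: 18 methyl 2-[(3S,4R,6R)-3-methoxy-4,6-dimethyl-6-(prop-2-yn-1-yl)-1,2-dioxan-3-yl]acetate
Product: 19 methyl 2-[(3S,4R,6R)-4,6-dimethyl-6-(prop-2-yn-1-yl)-1,2-dioxan-3-yl]acetate
Conditions: Et3SiH (5 equiv), TMSOTf (0.5 equiv), CH2Cl2, −78 → −20 °C
Reagents that add atoms: none
Why: Ionic (silane) reduction of a ketal, a reaction type used on peroxyketals and on cyclic ketals bearing an acetate arm: the C3 methoxy group ionises to the peroxycarbenium ion and hydride enters pseudo-axially on the half-chair that keeps C4-Me pseudo-equatorial and avoids a 1,3-diaxial contact between C4-Me and the C6 arm, which sets C3 as S with H axial and the acetate arm equatorial, trans to C4-Me.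

Step 10
Reactants: 19 methyl 2-[(3S,4R,6R)-4,6-dimethyl-6-(prop-2-yn-1-yl)-1,2-dioxan-3-yl]acetate
Product: 21 methyl 2-[(3S,4R,6R)-6-[(2E)-3-iodo-2-methylprop-2-en-1-yl]-4,6-dimethyl-1,2-dioxan-3-yl]acetate, via alkenylalane 20 (not isolated)
Conditions: Me3Al (3 equiv), Cp2ZrCl2 (0.3 equiv), H2O (1 equiv), CH2Cl2, −23 °C; then I2, THF, −23 → 0 °C
Reagents that add atoms: trimethylaluminium, C[Al](C)C; iodine, II
Why: Negishi zirconium-catalysed carboalumination: syn addition of methyl and aluminium across the terminal alkyne with aluminium on the terminal carbon gives alkenylalane 20, and iodinolysis with retention gives the E vinyl iodide; the water-accelerated variant at −23 °C keeps contact of the ester and the peroxide with the organoaluminium short.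

Step 11
Reactants: 22 allylbenzene; 23 isopropenylboronic acid pinacol ester
Product: 24 4,4,5,5-tetramethyl-2-[(2Z)-4-phenylbut-2-en-2-yl]-1,3,2-dioxaborolane
Conditions: second-generation Grubbs catalyst RuCl2(=CHPh)(H2IMes)(PCy3) (5 mol %), 22 (2 equiv), CH2Cl2, 40 °C
Reagents that add atoms: none
Why: Olefin cross-metathesis between a terminal alkene and a 1,1-disubstituted vinylboronate, which is expected to place the bulky boronate trans to the benzyl arm (the Z descriptor of 24).

Step 12
Reactants: 21 methyl 2-[(3S,4R,6R)-6-[(2E)-3-iodo-2-methylprop-2-en-1-yl]-4,6-dimethyl-1,2-dioxan-3-yl]acetate; 24 4,4,5,5-tetramethyl-2-[(2Z)-4-phenylbut-2-en-2-yl]-1,3,2-dioxaborolane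
Product: 25 methyl 2-[(3S,4R,6R)-6-[(2E,4E)-2,4-dimethyl-6-phenylhexa-2,4-dien-1-yl]-4,6-dimethyl-1,2-dioxan-3-yl]acetate
Conditions: PdCl2(dppf) (5 mol %), K3PO4 (3 equiv), THF/H2O (10:1), rt → 40 °C
Reagents that add atoms: none
Why: Suzuki–Miyaura coupling of an alkenyl iodide with an alkenylboronate, with retention of both alkene geometries; a chelating-phosphine palladium catalyst without free triarylphosphine and a mild phosphate base are chosen to spare the peroxide and the base-sensitive β-peroxy ester.

**Compound list**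

1 | (4S)-4-benzyl-3-propanoyl-1,3-oxazolidin-2-one | CCC(=O)N1[C@@H](Cc2ccccc2)COC1=O | starting material
2 | allyl iodide (3-iodoprop-1-ene) | C=CCI | starting material
3 | sodium (Z)-enolate of 1 | C/C=C(\[O-])N1[C@@H](Cc2ccccc2)COC1=O.[Na+] | intermediate
4 | (4S)-4-benzyl-3-[(2R)-2-methylpent-4-enoyl]-1,3-oxazolidin-2-one | C=CC[C@@H](C)C(=O)N1[C@@H](Cc2ccccc2)COC1=O | intermediate
5 | (4S)-4-benzyl-3-[(2R)-2-methyl-3-(1,2,4-trioxolan-3-yl)propanoyl]-1,3-oxazolidin-2-one (ozonide, mixture at the trioxolane carbon) | C1(C[C@@H](C)C(=O)N2[C@@H](Cc3ccccc3)COC2=O)OCOO1 | intermediate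
6 | (4S)-4-benzyl-3-[(2R)-2-methyl-4-oxobutanoyl]-1,3-oxazolidin-2-one | O=CC[C@@H](C)C(=O)N1[C@@H](Cc2ccccc2)COC1=O | intermediate
7 | propargyl bromide (3-bromoprop-1-yne) | C#CCBr | starting material
8 | allenylzinc bromide | C=C=C[Zn]Br | intermediate
9 | (4S)-4-benzyl-3-[(2R,4RS)-4-hydroxy-2-methylhept-6-ynoyl]-1,3-oxazolidin-2-one | C#CCC(O)C[C@@H](C)C(=O)N1[C@@H](Cc2ccccc2)COC1=O | intermediate
10 | (3R,5RS)-3-methyl-5-(prop-2-yn-1-yl)oxolan-2-one | C#CCC1C[C@@H](C)C(=O)O1 | intermediate
11 | methyl acetate | COC(C)=O | starting material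
12 | lithium enolate of methyl acetate (lithium 1-methoxyethen-1-olate) | [Li+].[O-]C(=C)OC | intermediate
13 | methyl (4R,6RS)-6-hydroxy-4-methyl-3-oxonon-8-ynoate | COC(=O)CC(=O)[C@H](C)CC(O)CC#C | intermediate
14 | methyl (4R)-4-methyl-3,6-dioxonon-8-ynoate | COC(=O)CC(=O)[C@H](C)CC(=O)CC#C | intermediate
15 | methyl (4R)-6-hydroperoxy-6-hydroxy-4-methyl-3-oxonon-8-ynoate (mixture at C6) | COC(=O)CC(=O)[C@H](C)CC(O)(OO)CC#C | intermediate
16 | methyl 2-[(3S,4R,6R)-3,6-dihydroxy-4-methyl-6-(prop-2-yn-1-yl)-1,2-dioxan-3-yl]acetate (diaxial diol drawn) | COC(=O)C[C@]1(O)OO[C@@](O)(CC#C)C[C@H]1C | intermediate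
17 | methyl 2-[(3S,4R,6R)-3,6-dimethoxy-4-methyl-6-(prop-2-yn-1-yl)-1,2-dioxan-3-yl]acetate (diaxial dimethoxy form drawn) | COC(=O)C[C@]1(OC)OO[C@@](OC)(CC#C)C[C@H]1C | intermediate
18 | methyl 2-[(3S,4R,6R)-3-methoxy-4,6-dimethyl-6-(prop-2-yn-1-yl)-1,2-dioxan-3-yl]acetate | COC(=O)C[C@]1(OC)OO[C@@](C)(CC#C)C[C@H]1C | intermediate
19 | methyl 2-[(3S,4R,6R)-4,6-dimethyl-6-(prop-2-yn-1-yl)-1,2-dioxan-3-yl]acetate | COC(=O)C[C@@H]1OO[C@@](C)(CC#C)C[C@H]1C | intermediate
20 | methyl 2-[(3S,4R,6R)-6-[(2E)-3-(dimethylalumanyl)-2-methylprop-2-en-1-yl]-4,6-dimethyl-1,2-dioxan-3-yl]acetate | COC(=O)C[C@@H]1OO[C@@](C)(C/C(C)=C/[Al](C)C)C[C@H]1C | intermediate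
21 | methyl 2-[(3S,4R,6R)-6-[(2E)-3-iodo-2-methylprop-2-en-1-yl]-4,6-dimethyl-1,2-dioxan-3-yl]acetate | COC(=O)C[C@@H]1OO[C@@](C)(C/C(C)=C/I)C[C@H]1C | intermediate
22 | allylbenzene | C=CCc1ccccc1 | starting material
23 | isopropenylboronic acid pinacol ester (4,4,5,5-tetramethyl-2-(prop-1-en-2-yl)-1,3,2-dioxaborolane) | CC(=C)B1OC(C)(C)C(C)(C)O1 | starting material
24 | 4,4,5,5-tetramethyl-2-[(2Z)-4-phenylbut-2-en-2-yl]-1,3,2-dioxaborolane | CC1(C)OB(OC1(C)C)/C(C)=C/Cc1ccccc1 | intermediate
25 | methyl 2-[(3S,4R,6R)-6-[(2E,4E)-2,4-dimethyl-6-phenylhexa-2,4-dien-1-yl]-4,6-dimethyl-1,2-dioxan-3-yl]acetate | COC(=O)C[C@@H]1OO[C@@](C)(C/C(C)=C/C(C)=C/Cc2ccccc2)C[C@H]1C | target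

**Step count**

Total step count: 12. Longest linear sequence: 11 steps (steps 1–10, then 12); step 11 makes the coupling partner.

**Steps most likely to fail**

1. Step 8 (Proposed new method). The O–O bond may be cleaved by the organoaluminium, ionisation may also occur at C3, or the C6 cation may lose a proton instead of capturing methyl. The fallback uses known chemistry (tertiary peroxide by Mukaiyama–Isayama hydroperoxysilylation, ring closure by intramolecular peroxy-Michael addition) and sets out from lactone 10. Reduction with iBu2AlH (CH2Cl2, −78 °C) gives the lactol (3R,5RS)-3-methyl-5-(prop-2-yn-1-yl)oxolan-2-ol F1. Wittig reaction with Ph3P=CHCO2Me opens it to methyl (2E,4R,6RS)-6-hydroxy-4-methylnon-2-en-8-ynoate F2. Buffered Dess–Martin oxidation gives methyl (2E,4R)-4-methyl-6-oxonon-2-en-8-ynoate F3. Non-basic Takai–Lombardo methylenation (Zn, CH2Br2, TiCl4) gives methyl (2E,4R)-4-methyl-6-methylidenenon-2-en-8-ynoate F4. Co(acac)2, O2 and Et3SiH should add H and OOSiEt3 across the 1,1-disubstituted alkene in the Markovnikov sense, in preference to the enoate and the alkyne, to give methyl (2E,4R,6RS)-4,6-dimethyl-6-[(triethylsilyl)peroxy]non-2-en-8-ynoate F5. Bu4NF/AcOH frees methyl (2E,4R,6RS)-6-hydroperoxy-4,6-dimethylnon-2-en-8-ynoate F6, which closes with Et2NH in CF3CH2OH by 6-exo-trig peroxy-Michael addition, 3,4-trans under equilibrating conditions. C6 is not controlled in this sequence, so 19 would have to be separated from its C6 epimer by chromatography. The route is rejoined at 19, and steps 4 to 9 are bypassed.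

2. Step 6 (key step). H2O2 may add twice at C6 (geminal dihydroperoxide), peroxyketalisation may run intermolecularly to oligomers, or the weakly electrophilic β-keto ester carbonyl may fail to close the ring. The fallback changes the electrophile from carbonyl to ketal and sets out from 14. Treatment with MeOH, HC(OMe)3 and PPTS gives the cyclic bis-ketal methyl 2-[(3R)-2,5-dimethoxy-3-methyl-5-(prop-2-yn-1-yl)oxolan-2-yl]acetate F7. Acid-catalysed perhydrolysis of F7 (ethereal H2O2, 1 equiv, HC(OMe)3, catalytic camphorsulfonic acid, CH2Cl2, 0 °C) should exchange the ring oxygen for the O–O unit through the methoxy oxocarbenium ions. This gives the bis-methyl peroxyketal 17 directly, where the route is rejoined without passing through 16.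

3. Step 10. The organoaluminium–zirconium reagent may reduce the O–O bond or attack the ester before carbometalation is complete. The fallback moves the carbometalation ahead of ring formation and sets out from lactone 10. Carboalumination under the conditions of step 10 gives the alkenylalane (3R,5RS)-5-[(2E)-3-(dimethylalumanyl)-2-methylprop-2-en-1-yl]-3-methyloxolan-2-one F8 (not isolated), and iodinolysis gives (3R,5RS)-5-[(2E)-3-iodo-2-methylprop-2-en-1-yl]-3-methyloxolan-2-one F9. F9 is then taken through the operations of steps 4 to 8, in which the vinyl iodide should be a spectator: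
- Claisen opening gives methyl (4R,6RS,8E)-6-hydroxy-9-iodo-4,8-dimethyl-3-oxonon-8-enoate F10.
- Dess–Martin oxidation gives methyl (4R,8E)-9-iodo-4,8-dimethyl-3,6-dioxonon-8-enoate F11.
- Peroxyketalisation with H2O2 gives methyl 2-[(3S,4R,6R)-3,6-dihydroxy-6-[(2E)-3-iodo-2-methylprop-2-en-1-yl]-4-methyl-1,2-dioxan-3-yl]acetate F12.
- Methanol exchange gives methyl 2-[(3S,4R,6R)-6-[(2E)-3-iodo-2-methylprop-2-en-1-yl]-3,6-dimethoxy-4-methyl-1,2-dioxan-3-yl]acetate F13.
- Methyl transfer gives methyl 2-[(3S,4R,6R)-6-[(2E)-3-iodo-2-methylprop-2-en-1-yl]-3-methoxy-4,6-dimethyl-1,2-dioxan-3-yl]acetate F14.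

Silane reduction of F14 as in step 9 gives 21, where the route is rejoined.

**Further compounds**

F1 | step 8 | (3R,5RS)-3-methyl-5-(prop-2-yn-1-yl)oxolan-2-ol | C#CCC1C[C@@H](C)C(O)O1
F2 | step 8 | methyl (2E,4R,6RS)-6-hydroxy-4-methylnon-2-en-8-ynoate | COC(=O)/C=C/[C@H](C)CC(O)CC#C
F3 | step 8 | methyl (2E,4R)-4-methyl-6-oxonon-2-en-8-ynoate | COC(=O)/C=C/[C@H](C)CC(=O)CC#C
F4 | step 8 | methyl (2E,4R)-4-methyl-6-methylidenenon-2-en-8-ynoate | COC(=O)/C=C/[C@H](C)CC(=C)CC#C
F5 | step 8 | methyl (2E,4R,6RS)-4,6-dimethyl-6-[(triethylsilyl)peroxy]non-2-en-8-ynoate | COC(=O)/C=C/[C@H](C)CC(C)(OO[Si](CC)(CC)CC)CC#C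
F6 | step 8 | methyl (2E,4R,6RS)-6-hydroperoxy-4,6-dimethylnon-2-en-8-ynoate | COC(=O)/C=C/[C@H](C)CC(C)(OO)CC#C
F7 | step 6 | methyl 2-[(3R)-2,5-dimethoxy-3-methyl-5-(prop-2-yn-1-yl)oxolan-2-yl]acetate | COC(=O)CC1(OC)OC(OC)(CC#C)C[C@H]1C
F8 | step 10 | (3R,5RS)-5-[(2E)-3-(dimethylalumanyl)-2-methylprop-2-en-1-yl]-3-methyloxolan-2-one | C[Al](C)/C=C(C)/CC1C[C@@H](C)C(=O)O1
F9 | step 10 | (3R,5RS)-5-[(2E)-3-iodo-2-methylprop-2-en-1-yl]-3-methyloxolan-2-one | I/C=C(C)/CC1C[C@@H](C)C(=O)O1
F10 | step 10 | methyl (4R,6RS,8E)-6-hydroxy-9-iodo-4,8-dimethyl-3-oxonon-8-enoate | COC(=O)CC(=O)[C@H](C)CC(O)C/C(C)=C/I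
F11 | step 10 | methyl (4R,8E)-9-iodo-4,8-dimethyl-3,6-dioxonon-8-enoate | COC(=O)CC(=O)[C@H](C)CC(=O)C/C(C)=C/I
F12 | step 10 | methyl 2-[(3S,4R,6R)-3,6-dihydroxy-6-[(2E)-3-iodo-2-methylprop-2-en-1-yl]-4-methyl-1,2-dioxan-3-yl]acetate | COC(=O)C[C@]1(O)OO[C@@](O)(C/C(C)=C/I)C[C@H]1C
F13 | step 10 | methyl 2-[(3S,4R,6R)-6-[(2E)-3-iodo-2-methylprop-2-en-1-yl]-3,6-dimethoxy-4-methyl-1,2-dioxan-3-yl]acetate | COC(=O)C[C@]1(OC)OO[C@@](OC)(C/C(C)=C/I)C[C@H]1C
F14 | step 10 | methyl 2-[(3S,4R,6R)-6-[(2E)-3-iodo-2-methylprop-2-en-1-yl]-3-methoxy-4,6-dimethyl-1,2-dioxan-3-yl]acetate | COC(=O)C[C@]1(OC)OO[C@@](C)(C/C(C)=C/I)C[C@H]1C
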